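**Retrosynthetic overview**
1. The (R)-hemiketal comes from its C2 levulinate ester. The ester cannot ring-open, so C2 is locked, and release of the free hemiketal is the last operation.
2. The furanone ring comes from a 3-alkyl-4-hydroxy-5-methylcoumarin plus O2 minus CO2 (C3 hydroperoxide, dioxetanone, open 1,2-diketone, lactol), which mirrors the likely origin of this nor-coumarin skeleton. The racemising lactol is converted into one ester by acylative dynamic kinetic resolution in the same flask.
3. The C3–C1' bond comes from allyl ("prenyl") transfer from a C15 allylic acetate to 4-hydroxy-5-methylcoumarin under Pd catalysis.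
4. The C15 chain comes from geranyl acetate (C10) and 2-methylbut-3-yn-2-ol (C5) by allylic oxidation, acetylide addition and redox isomerisation to the (E)-γ-hydroxy dienone.
5. Ring order: the benzene ring is bought, the pyranone ring is closed first by β-keto ester lactonisation, and it is contracted to the furanone ring last.

Assumption: C2 is (R) as read from the SMILES; a free 2-hydroxybenzofuran-3(2H)-one can racemise through its open 1,2-diketone, so the hemiketal is kept cold, aprotic and faintly acidic once released, and the HyperBTM antipode is chosen by analogy with related lactols and confirmed on 16 (both antipodes are sold).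

**Step 1**
Reactants: 1 geranyl acetate
Product: 3 (2E,6E)-3,7-dimethyl-8-oxoocta-2,6-dien-1-yl acetate, via 8-hydroxygeranyl acetate 2 (not isolated)
Conditions: SeO2 (1.1 equiv), 1,4-dioxane, 80 °C, 3 h
Reagents that add atoms: selenium dioxide, O=[Se]=O
Why: Riley allylic oxidation (ene reaction then [2,3]-sigmatropic shift) selects the electron-rich distal trisubstituted alkene and its (E)-methyl group, because the alkene next to the acetate is inductively deactivated, and a second oxidation of 2 by the same reagent gives the (E)-enal with the 2E alkene untouched.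

**Step 2**
Reactants: 3 (2E,6E)-3,7-dimethyl-8-oxoocta-2,6-dien-1-yl acetate; 4 2-methylbut-3-yn-2-ol
Product: 6 (2E,6E)-8,11-dihydroxy-3,7,11-trimethyldodeca-2,6-dien-9-yn-1-yl acetate (racemic at C8), via dilithiated alkynol 5 (not isolated)
Conditions: 4 (1.2 equiv), n-BuLi (2.4 equiv), THF, −78 to 0 °C; then 3, −78 °C, 30 min; AcOH quench at −78 °C
Reagents that add atoms: none
Why: In this 1,2-addition of a lithium acetylide to an enal, the acetylide carbon of 5 adds to the aldehyde at −78 °C much faster than either anionic site attacks the acetate, and the new C8 carbinol centre forms as a racemate that step 3 erases.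

**Step 3**
Reactants: 6 (2E,6E)-8,11-dihydroxy-3,7,11-trimethyldodeca-2,6-dien-9-yn-1-yl acetate
Product: 7 (2E,6E,9E)-11-hydroxy-3,7,11-trimethyl-8-oxododeca-2,6,9-trien-1-yl acetate
Conditions: RuCl(η5-C9H7)(PPh3)2 (5 mol %), In(OTf)3 (5 mol %), camphorsulfonic acid (5 mol %), THF, 65 °C
Reagents that add atoms: none
Why: In this ruthenium-catalysed redox isomerisation of a propargylic alcohol (Trost type), the carbinol hydride moves to the alkyne at ruthenium and protonolysis releases the conjugated (E)-enone, so C8 becomes the ketone and C9=C10 the trans alkene in one step, while the tertiary carbinol (no carbinol H), the trisubstituted alkenes and the acetate have no such pathway.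

**Step 4**
Reactants: 8 1-(2-hydroxy-6-methylphenyl)ethan-1-one
Product: 10 4-hydroxy-5-methyl-2H-chromen-2-one, via beta-keto ester 9 (not isolated)
Conditions: NaH (3.5 equiv), (EtO)2CO (5 equiv), toluene, 110 °C; then aq HCl
Reagents that add atoms: diethyl carbonate, CCOC(=O)OCC
Why: Claisen-type C-ethoxycarbonylation of the ketone enolate gives 9, whose phenoxide lactonises onto the ester, which is the same β-ketoacyl-to-phenol closure that releases the polyketide chain as a 4-hydroxycoumarin; no stereocentre is formed.

**Step 5**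
Reactants: 7 (2E,6E,9E)-11-hydroxy-3,7,11-trimethyl-8-oxododeca-2,6,9-trien-1-yl acetate; 10 4-hydroxy-5-methyl-2H-chromen-2-one
Product: 11 4-hydroxy-3-[(2E,6E,9E)-11-hydroxy-3,7,11-trimethyl-8-oxododeca-2,6,9-trien-1-yl]-5-methyl-2H-chromen-2-one
Conditions: Pd(PPh3)4 (5 mol %), 10 (1.5 equiv), Et3N (1.5 equiv), THF, 40 °C
Reagents that add atoms: none
Why: In this Tsuji–Trost allylation, the laboratory counterpart of C3 prenyl transfer, zerovalent palladium ionises the primary allylic acetate and the soft, acidic coumarin enolate (pKa about 5) attacks the unhindered allyl terminus to give the linear C3-alkylated product with 2E geometry kept, while excess 10 suppresses double allylation and the hindered enone carbons are too slow for Michael addition at 40 °C.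

**Step 6**
Reactants: 11 4-hydroxy-3-[(2E,6E,9E)-11-hydroxy-3,7,11-trimethyl-8-oxododeca-2,6,9-trien-1-yl]-5-methyl-2H-chromen-2-one
Product: 16 (2S)-2-[(2E,6E,9E)-11-hydroxy-3,7,11-trimethyl-8-oxododeca-2,6,9-trien-1-yl]-4-methyl-3-oxo-2,3-dihydro-1-benzofuran-2-yl 4-oxopentanoate, via C3 hydroperoxide 12 (not isolated), via dioxetanone 13 (not isolated), via open triketone 14 (not isolated), via racemic lactol 15 (not isolated)
Conditions: (a) O2 (1 atm), tetraphenylporphyrin (1 mol %), DIPEA (1.1 equiv), CHCl3, white LED behind a 495 nm long-pass filter, −40 °C, stop at full conversion of 11, then dark, 0 °C, Ar purge; (b) (2R,3S)-HyperBTM (10 mol %), levulinic anhydride (1.6 equiv), DIPEA (1.0 equiv), 0 to 20 °C, dark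
Reagents that add atoms: dioxygen, O=O; levulinic anhydride, CC(=O)CCC(=O)OC(=O)CCC(C)=O
Why: Proposed new method: the ammonium enolate of 11 takes up singlet oxygen at C3 far faster than the isolated trisubstituted alkene or the electron-poor dienone can react, the peroxide of 12 attacks its own aryl-ester carbonyl to give 13 (as in aryl-ester chemiluminescence), 13 loses CO2 to give 14, and the freed phenol closes onto the new ketone to form the furanone ring of 15; because 15 racemises through 14 under amine base while the acylated isothiourea recognises the ketone carbonyl next to the carbinol, one enantiomer is esterified irreversibly and C2 is fixed as (S)-16, the unactivated side-chain tertiary alcohol staying free; the closest known reaction types are enolate photooxygenation with oxidative decarboxylation of α-hydroperoxy acid derivatives and the isothiourea-catalysed acylative dynamic kinetic resolution of tetrasubstituted benzoxazinone and morpholinone lactols.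

**Step 7**
Reactants: 16 (2S)-2-[(2E,6E,9E)-11-hydroxy-3,7,11-trimethyl-8-oxododeca-2,6,9-trien-1-yl]-4-methyl-3-oxo-2,3-dihydro-1-benzofuran-2-yl 4-oxopentanoate
Product: 18 (2R)-2-hydroxy-2-[(2E,6E,9E)-11-hydroxy-3,7,11-trimethyl-8-oxododeca-2,6,9-trien-1-yl]-4-methyl-1-benzofuran-3(2H)-one (CNP0266980.1), via levulinate hydrazone 17 (not isolated)
Conditions: N2H4·H2O (1.05 equiv), AcOH (5 equiv), pyridine (5 equiv), CH2Cl2, −10 °C, 20 min; cold pH 5 citrate wash, fast chromatography on neutral silica at 0 °C
Reagents that add atoms: none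
Why: In this assisted (hydrazinolytic) levulinate cleavage, hydrazine condenses with the unhindered methyl ketone much faster than with the hindered conjugated ketones and the NH2 of 17 cyclises onto the ester carbonyl, so only the acyl–O bond breaks and both C2–O bonds are retained (the descriptor changes from S to R only because the CIP ranks of the two oxygens swap), while the faintly acidic cold buffer delivers the neutral hemiketal without passing through its alkoxide, the species that opens to 14.

**Compound list**
1 | geranyl acetate | CC(C)=CCC/C(C)=C/COC(C)=O | starting material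
2 | (2E,6E)-8-hydroxy-3,7-dimethylocta-2,6-dien-1-yl acetate | CC(=O)OC/C=C(\C)CC/C=C(\C)CO | intermediate (not isolated)
3 | (2E,6E)-3,7-dimethyl-8-oxoocta-2,6-dien-1-yl acetate | CC(=O)OC/C=C(\C)CC/C=C(\C)C=O | intermediate
4 | 2-methylbut-3-yn-2-ol | C#CC(C)(C)O | starting material
5 | dilithio derivative of 2-methylbut-3-yn-2-ol (O-Li, C-Li) | [Li]C#CC(C)(C)O[Li] | intermediate (not isolated)
6 | (2E,6E)-8,11-dihydroxy-3,7,11-trimethyldodeca-2,6-dien-9-yn-1-yl acetate, racemic at C8 | CC(=O)OC/C=C(\C)CC/C=C(\C)C(O)C#CC(C)(C)O | intermediate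
7 | (2E,6E,9E)-11-hydroxy-3,7,11-trimethyl-8-oxododeca-2,6,9-trien-1-yl acetate | CC(=O)OC/C=C(\C)CC/C=C(\C)C(=O)/C=C/C(C)(C)O | intermediate
8 | 1-(2-hydroxy-6-methylphenyl)ethan-1-one | CC(=O)c1c(C)cccc1O | starting material
9 | ethyl 3-(2-hydroxy-6-methylphenyl)-3-oxopropanoate | CCOC(=O)CC(=O)c1c(C)cccc1O | intermediate (not isolated)
10 | 4-hydroxy-5-methyl-2H-chromen-2-one | Cc1cccc2oc(=O)cc(O)c12 | intermediate
11 | 4-hydroxy-3-[(2E,6E,9E)-11-hydroxy-3,7,11-trimethyl-8-oxododeca-2,6,9-trien-1-yl]-5-methyl-2H-chromen-2-one | Cc1cccc2oc(=O)c(C/C=C(\C)CC/C=C(\C)C(=O)/C=C/C(C)(C)O)c(O)c12 | intermediate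
12 | 3-hydroperoxy-3-[(2E,6E,9E)-11-hydroxy-3,7,11-trimethyl-8-oxododeca-2,6,9-trien-1-yl]-5-methylchromane-2,4-dione, racemic | Cc1cccc2OC(=O)C(OO)(C/C=C(\C)CC/C=C(\C)C(=O)/C=C/C(C)(C)O)C(=O)c12 | intermediate (not isolated)
13 | 4-(2-hydroxy-6-methylbenzoyl)-4-[(2E,6E,9E)-11-hydroxy-3,7,11-trimethyl-8-oxododeca-2,6,9-trien-1-yl]-1,2-dioxetan-3-one, racemic | Cc1cccc(O)c1C(=O)C1(C/C=C(\C)CC/C=C(\C)C(=O)/C=C/C(C)(C)O)OOC1=O | intermediate (not isolated)
14 | (4E,8E,11E)-13-hydroxy-1-(2-hydroxy-6-methylphenyl)-5,9,13-trimethyltetradeca-4,8,11-triene-1,2,10-trione | Cc1cccc(O)c1C(=O)C(=O)C/C=C(\C)CC/C=C(\C)C(=O)/C=C/C(C)(C)O | intermediate (not isolated)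
15 | racemic 2-hydroxy-2-[(2E,6E,9E)-11-hydroxy-3,7,11-trimethyl-8-oxododeca-2,6,9-trien-1-yl]-4-methyl-1-benzofuran-3(2H)-one | C/C(=C\CC1(O)Oc2cccc(C)c2C1=O)CC/C=C(\C)C(=O)/C=C/C(C)(C)O | intermediate (not isolated)
16 | (2S)-2-[(2E,6E,9E)-11-hydroxy-3,7,11-trimethyl-8-oxododeca-2,6,9-trien-1-yl]-4-methyl-3-oxo-2,3-dihydro-1-benzofuran-2-yl 4-oxopentanoate | C/C(=C\C[C@@]1(OC(=O)CCC(C)=O)Oc2cccc(C)c2C1=O)CC/C=C(\C)C(=O)/C=C/C(C)(C)O | intermediate
17 | hydrazone of 16 at the levulinate ketone, (2S) | C/C(=C\C[C@@]1(OC(=O)CCC(C)=NN)Oc2cccc(C)c2C1=O)CC/C=C(\C)C(=O)/C=C/C(C)(C)O | intermediate (not isolated)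
18 | (2R)-2-hydroxy-2-[(2E,6E,9E)-11-hydroxy-3,7,11-trimethyl-8-oxododeca-2,6,9-trien-1-yl]-4-methyl-1-benzofuran-3(2H)-one | C/C(=C\C[C@@]1(O)Oc2cccc(C)c2C1=O)CC/C=C(\C)C(=O)/C=C/C(C)(C)O | target

**Total step count:** 7. **Longest linear sequence:** 6 (steps 1, 2, 3, 5, 6, 7, from geranyl acetate).

**Three steps most likely to fail**

Step 6. There are four main risks:
- Singlet oxygen may also attack the C2'=C3' alkene in an ene reaction.
- 12 may be reduced by unreacted enolate.
- The phenol of 14 may be acylated.
- The levulinoyl donor may give lower selectivity than branched anhydrides.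

The fallback sets out from 11 and returns at 15, without light or singlet oxygen. The enolate of 11 is hydroxylated with 2-(phenylsulfonyl)-3-phenyloxaziridine (Et3N, THF, 0 °C) to give 3-hydroxy-3-[(2E,6E,9E)-11-hydroxy-3,7,11-trimethyl-8-oxododeca-2,6,9-trien-1-yl]-5-methylchromane-2,4-dione F2. Aqueous NaHCO3/THF opens the lactone and the acid decarboxylates to the acyloin (4E,8E,11E)-2,13-dihydroxy-1-(2-hydroxy-6-methylphenyl)-5,9,13-trimethyltetradeca-4,8,11-triene-1,10-dione F3. Air with Cu(OAc)2 (10 mol %) in MeCN oxidises this to 14, which closes to 15. Lactol 15 is then isolated and the acylative resolution to 16 is run and optimised as a separate operation. Because 16 is configurationally stable, its enantiomer ratio can be measured and improved before release.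

Step 7. The buffer may catalyse ring opening and so cause partial racemisation, and hydrazine may capture 14 or the dienone. The fallback sets out from 15, isolated by stopping step 6 after the oxygenation stage, and returns at 18. It uses physical resolution instead of trap and release. The racemate is separated by preparative supercritical-fluid chromatography on an immobilised amylose phase (CO2/2-propanol, no additive, 10 °C). The unwanted (2S)-2-hydroxy-2-[(2E,6E,9E)-11-hydroxy-3,7,11-trimethyl-8-oxododeca-2,6,9-trien-1-yl]-4-methyl-1-benzofuran-3(2H)-one F4 is re-racemised with DIPEA in CHCl3 and recycled.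

Step 3. The acid co-catalysts may ionise the carbinol, which is both allylic and propargylic, and the alkyne flanked by a tertiary carbinol may bind ruthenium slowly. The fallback sets out from 6 and returns at 7, replacing the internal hydride shift by separate reduction and oxidation. Trans-selective semihydrogenation (Cp*RuCl(cod)/AgOTf, 5 mol % each, H2 10 bar, CH2Cl2) gives (2E,6E,9E)-8,11-dihydroxy-3,7,11-trimethyldodeca-2,6,9-trien-1-yl acetate F1. MnO2 in CH2Cl2 then oxidises only its secondary doubly allylic alcohol to give 7.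

**Further compounds**
F1 | step 3 | (2E,6E,9E)-8,11-dihydroxy-3,7,11-trimethyldodeca-2,6,9-trien-1-yl acetate, racemic at C8 | CC(=O)OC/C=C(\C)CC/C=C(\C)C(O)/C=C/C(C)(C)O
F2 | step 6 | 3-hydroxy-3-[(2E,6E,9E)-11-hydroxy-3,7,11-trimethyl-8-oxododeca-2,6,9-trien-1-yl]-5-methylchromane-2,4-dione, racemic | Cc1cccc2OC(=O)C(O)(C/C=C(\C)CC/C=C(\C)C(=O)/C=C/C(C)(C)O)C(=O)c12
F3 | step 6 | (4E,8E,11E)-2,13-dihydroxy-1-(2-hydroxy-6-methylphenyl)-5,9,13-trimethyltetradeca-4,8,11-triene-1,10-dione, racemic | Cc1cccc(O)c1C(=O)C(O)C/C=C(\C)CC/C=C(\C)C(=O)/C=C/C(C)(C)O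
F4 | step 7 | (2S)-2-hydroxy-2-[(2E,6E,9E)-11-hydroxy-3,7,11-trimethyl-8-oxododeca-2,6,9-trien-1-yl]-4-methyl-1-benzofuran-3(2H)-one | C/C(=C\C[C@]1(O)Oc2cccc(C)c2C1=O)CC/C=C(\C)C(=O)/C=C/C(C)(C)O
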